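Prostanoid numbering is used throughout: C1 is the lactone carbonyl, ring A is the cyclopentanone C8–C12, and ring B is the 13-membered lactone through C1–C8, C12–C15 and the C15 oxygen. The target is read as 8R,11R,12R,15S with 5Z,13E,17Z, the 11-acetate of prostaglandin E3 1,15-lactone.

- Retrosynthesis: the 5Z-olefin of ring B is traced back to a ring alkyne, whose C5–C6 triple bond is cut by alkyne metathesis into a but-2-ynyl group on C8 and a hept-5-ynoate on the C15 oxygen. The C15–O ester bond is cut next, then C7–C8 and C12–C13.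
- Forward: the C13–C20 alkenyl iodide is made from (Z)-hex-3-en-1-ol. Ring A is bought as a silyloxy enone and receives both side chains in one pot. C15 is esterified, the C11 silyl ether is exchanged for acetate, ring B is closed, and the ring alkyne is semihydrogenated.
- Stereochemistry: C11 comes with the enone and directs C12 (anti conjugate addition) and C8 (anti alkylation). C15 comes from a Sharpless kinetic resolution. 17Z comes from the starting hexenol, 13E from an E-distannylethene, 5Z from syn hydrogenation.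
- Enabling feature: the C5=C6 cis-olefin sits in the 13-membered ring B between the C4 and C7 methylenes. It can therefore be carried as a C5≡C6 triple bond, which a ring of this size holds and which two methyl-capped alkynes deliver.

Key step: step 12

Remark: hept-5-ynoic acid, (E)-1,2-bis(tributylstannyl)ethene and the (R)-silyloxy enone are assumed to be purchasable as such.

Step 1
Reactants: 1 (Z)-hex-3-en-1-ol
Product: 2 (Z)-hex-3-enal
Conditions: Dess–Martin periodinane, CH2Cl2, 0 °C to rt; short silica plug, used at once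
Reagents that add atoms: none
Why: Dess–Martin oxidation of a primary alcohol runs without base at or below room temperature, so the aldehyde should form without migration of the skipped Z-olefin into conjugation.

Step 2
Reactants: 2 (Z)-hex-3-enal; 3 (E)-1,2-bis(tributylstannyl)ethene
Product: 5 rac-(1E,5Z)-1-(tributylstannyl)octa-1,5-dien-3-ol, via (E)-2-(tributylstannyl)vinyllithium 4 (not isolated)
Conditions: 3, n-BuLi, THF, −78 °C; then 2, −78 °C; aq. NH4Cl
Reagents that add atoms: none
Why: Tin–lithium exchange on the E-distannane gives the E-stannylvinyllithium with retention, and its 1,2-addition to the aldehyde at −78 °C (alkenyllithium carbonyl addition) gives the C15 carbinol as a racemate that step 4 resolves.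

Step 3
Reactants: 5 rac-(1E,5Z)-1-(tributylstannyl)octa-1,5-dien-3-ol
Product: 6 rac-(1E,5Z)-1-iodoocta-1,5-dien-3-ol
Conditions: I2, CH2Cl2, 0 °C; aq. Na2S2O3
Reagents that add atoms: iodine, II
Why: Iododestannylation is an ipso electrophilic substitution at the alkenyl carbon that keeps the E-geometry and should far outpace any reaction of iodine with the isolated Z-olefin.

Step 4
Reactants: 6 rac-(1E,5Z)-1-iodoocta-1,5-dien-3-ol
Product: 7 (3S,1E,5Z)-1-iodoocta-1,5-dien-3-ol
Conditions: Ti(OiPr)4 (cat.), D-(−)-diisopropyl tartrate (cat.), t-BuOOH (0.6 equiv), 4 Å molecular sieves, CH2Cl2, −20 °C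
Reagents that add atoms: none
Why: Sharpless kinetic resolution: the titanium D-(−)-tartrate catalyst epoxidizes the (R)-allylic alcohol (matched pair) much faster than its enantiomer, so the unreacted alcohol should be recovered as the 15S carbinol, while the Z-olefin, only homoallylic to the hydroxyl, reacts far more slowly.

Step 5
Reactants: 7 (3S,1E,5Z)-1-iodoocta-1,5-dien-3-ol
Product: 8 (3S,1E,5Z)-1-iodo-3-(triethylsilyloxy)octa-1,5-diene
Conditions: Et3SiCl, imidazole, CH2Cl2, 0 °C
Reagents that add atoms: chlorotriethylsilane, CC[Si](Cl)(CC)CC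
Why: Standard silylation of a secondary allylic alcohol gives a triethylsilyl ether that survives t-BuLi and the zincate chemistry of step 7 and can later be cleaved beside the tert-butyldimethylsilyl ether at C11.

Step 6
Reactants: 9 1-bromobut-2-yne
Product: 10 1-iodobut-2-yne
Conditions: NaI, acetone, rt, dark; used freshly
Reagents that add atoms: sodium iodide, [Na+].[I-]
Why: Finkelstein halide exchange, driven by precipitation of NaBr from acetone, gives the more reactive propargylic iodide that the enolate alkylation of step 7 needs.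

Step 7
Reactants: 8 (3S,1E,5Z)-1-iodo-3-(triethylsilyloxy)octa-1,5-diene; 11 (R)-4-(tert-butyldimethylsilyloxy)cyclopent-2-en-1-one; 10 1-iodobut-2-yne
Product: 15 (2R,3R,4R)-2-(but-2-yn-1-yl)-4-(tert-butyldimethylsilyloxy)-3-[(3S,1E,5Z)-3-(triethylsilyloxy)octa-1,5-dien-1-yl]cyclopentan-1-one, via alkenyllithium 12 (not isolated), via lithium alkenyldimethylzincate 13 (not isolated), via zinc enolate 14 (not isolated)
Conditions: 8, t-BuLi (2 equiv), Et2O, −78 °C; Me2Zn, THF, −78 °C; 11, −78 °C; HMPA, 10 (excess), −78 to −40 °C; aq. NH4Cl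
Reagents that add atoms: none
Why: Three-component coupling by conjugate addition and enolate alkylation: iodine–lithium exchange with retention gives the E-alkenyllithium, its dimethylzincate adds 1,4 to the enone on the face opposite to the C11 silyloxy group (sets C12), and the regiodefined zinc enolate, slow to exchange protons, is propargylated at C8 anti to the new C12 chain (sets C8), giving the all-trans ring A.

Step 8
Reactants: 15 (2R,3R,4R)-2-(but-2-yn-1-yl)-4-(tert-butyldimethylsilyloxy)-3-[(3S,1E,5Z)-3-(triethylsilyloxy)octa-1,5-dien-1-yl]cyclopentan-1-one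
Product: 16 (2R,3R,4R)-2-(but-2-yn-1-yl)-4-(tert-butyldimethylsilyloxy)-3-[(3S,1E,5Z)-3-hydroxyocta-1,5-dien-1-yl]cyclopentan-1-one
Conditions: PPTS (cat.), MeOH–CH2Cl2, 0 °C
Reagents that add atoms: none
Why: Acid-catalysed methanolysis cleaves a triethylsilyl ether much faster than a secondary tert-butyldimethylsilyl ether, so the C15 hydroxyl should be freed selectively under conditions mild enough for the β-silyloxy ketone.

Step 9
Reactants: 16 (2R,3R,4R)-2-(but-2-yn-1-yl)-4-(tert-butyldimethylsilyloxy)-3-[(3S,1E,5Z)-3-hydroxyocta-1,5-dien-1-yl]cyclopentan-1-one; 17 hept-5-ynoic acid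
Product: 18 (3S,1E,5Z)-1-[(1R,2R,5R)-2-(but-2-yn-1-yl)-5-(tert-butyldimethylsilyloxy)-3-oxocyclopentyl]octa-1,5-dien-3-yl hept-5-ynoate
Conditions: DCC, DMAP (cat.), CH2Cl2, 0 °C to rt
Reagents that add atoms: none
Why: Steglich esterification (carbodiimide activation with DMAP as acyl-transfer catalyst) acylates the allylic C15 hydroxyl with retention, because the C–O bond of the alcohol is not broken.

Step 10
Reactants: 18 (3S,1E,5Z)-1-[(1R,2R,5R)-2-(but-2-yn-1-yl)-5-(tert-butyldimethylsilyloxy)-3-oxocyclopentyl]octa-1,5-dien-3-yl hept-5-ynoate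
Product: 19 (3S,1E,5Z)-1-[(1R,2R,5R)-2-(but-2-yn-1-yl)-5-hydroxy-3-oxocyclopentyl]octa-1,5-dien-3-yl hept-5-ynoate
Conditions: HF·pyridine, pyridine, THF, 0 °C to rt
Reagents that add atoms: none
Why: Desilylation with buffered HF·pyridine removes the C11 silyl ether under mildly acidic conditions that avoid base-induced loss of the β-oxygen and leave the allylic ester and both alkynes untouched.

Step 11
Reactants: 19 (3S,1E,5Z)-1-[(1R,2R,5R)-2-(but-2-yn-1-yl)-5-hydroxy-3-oxocyclopentyl]octa-1,5-dien-3-yl hept-5-ynoate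
Product: 20 (3S,1E,5Z)-1-[(1R,2R,5R)-5-acetoxy-2-(but-2-yn-1-yl)-3-oxocyclopentyl]octa-1,5-dien-3-yl hept-5-ynoate
Conditions: Ac2O, pyridine, CH2Cl2, 0 °C; prompt work-up
Reagents that add atoms: acetic anhydride, CC(=O)OC(C)=O
Why: Acylation of the secondary C11 alcohol with acetic anhydride in pyridine at 0 °C, without DMAP, retains the C11 configuration and should keep the β-acetoxy ketone from eliminating.

Step 12
Reactants: 20 (3S,1E,5Z)-1-[(1R,2R,5R)-5-acetoxy-2-(but-2-yn-1-yl)-3-oxocyclopentyl]octa-1,5-dien-3-yl hept-5-ynoate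
Product: 21 (8R,11R,12R,15S,13E,17Z)-11-acetoxy-9-oxoprosta-13,17-dien-5-yn-1,15-olide (5,6-didehydro macrolactone, ring B as cycloalkyne)
Conditions: Mo(≡CC6H4-4-OMe)(OSiPh3)3 (5–10 mol %), 5 Å molecular sieves, toluene (2 mM), rt
Reagents that add atoms: none
Why: The alkylidyne adds to one methyl-capped alkyne in a formal [2+2] step to a metallacyclobutadiene, cycloreversion releases but-2-yne and leaves the substrate bound as a new alkylidyne, and the same sequence at the second alkyne joins C5 to C6. The closest known reaction type is ring-closing alkyne metathesis of methyl-capped diyne esters to macrocyclic cycloalkynes with molybdenum alkylidynes carrying triphenylsilanolate ligands. Ring B closes as a 13-membered cycloalkyne by end-to-end union of the two alkyne termini, with both sp carbons becoming ring members, and closure is favoured over oligomerization by high dilution and by trapping of but-2-yne on the sieves. No stereocenter is formed, and C8, C11, C12 and C15 are spectators because the catalyst is neither basic nor protic. The step needs alkyne-over-alkene chemoselectivity and tolerance of a ketone, two esters and a β-acetoxy ketone: an alkylidyne does not engage the C13 and C17 olefins, and the neutral medium at ambient temperature should keep the acetate in place.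

Step 13
Reactants: 21 (8R,11R,12R,15S,13E,17Z)-11-acetoxy-9-oxoprosta-13,17-dien-5-yn-1,15-olide
Product: 22 (8R,11R,12R,15S,5Z,13E,17Z)-11-acetoxy-9-oxoprosta-5,13,17-trien-1,15-olide (target)
Conditions: H2 (1 atm), Pd/CaCO3–Pb(OAc)2 (Lindlar catalyst), quinoline, EtOAc–hexane, rt; stopped after one equivalent of H2
Reagents that add atoms: none
Why: Lindlar semihydrogenation delivers both hydrogens to the same face of the adsorbed ring alkyne, which fixes the 5Z geometry, while the poisoned catalyst should leave the disubstituted C13 and C17 olefins, the ketone and the esters alone.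

Compound list
1 | (Z)-hex-3-en-1-ol | CC/C=C\CCO | starting material
2 | (Z)-hex-3-enal | CC/C=C\CC=O | intermediate
3 | (E)-1,2-bis(tributylstannyl)ethene | CCCC[Sn](CCCC)(CCCC)/C=C/[Sn](CCCC)(CCCC)CCCC | starting material
4 | (E)-2-(tributylstannyl)vinyllithium (not isolated) | [Li]/C=C/[Sn](CCCC)(CCCC)CCCC | intermediate
5 | rac-(1E,5Z)-1-(tributylstannyl)octa-1,5-dien-3-ol | CC/C=C\CC(O)/C=C/[Sn](CCCC)(CCCC)CCCC | intermediate
6 | rac-(1E,5Z)-1-iodoocta-1,5-dien-3-ol | CC/C=C\CC(O)/C=C/I | intermediate
7 | (3S,1E,5Z)-1-iodoocta-1,5-dien-3-ol | CC/C=C\C[C@H](O)/C=C/I | intermediate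
8 | (3S,1E,5Z)-1-iodo-3-(triethylsilyloxy)octa-1,5-diene | CC/C=C\C[C@H](O[Si](CC)(CC)CC)/C=C/I | intermediate
9 | 1-bromobut-2-yne | CC#CCBr | starting material
10 | 1-iodobut-2-yne | CC#CCI | intermediate
11 | (R)-4-(tert-butyldimethylsilyloxy)cyclopent-2-en-1-one | O=C1C=C[C@H](O[Si](C)(C)C(C)(C)C)C1 | starting material
12 | [(3S,1E,5Z)-3-(triethylsilyloxy)octa-1,5-dien-1-yl]lithium (not isolated) | CC/C=C\C[C@H](O[Si](CC)(CC)CC)/C=C/[Li] | intermediate
13 | lithium dimethyl[(3S,1E,5Z)-3-(triethylsilyloxy)octa-1,5-dien-1-yl]zincate (not isolated) | CC/C=C\C[C@H](O[Si](CC)(CC)CC)/C=C/[Zn-](C)C.[Li+] | intermediate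
14 | C8–C9 enolate of the conjugate adduct, lithium enolate associated with Me2Zn (not isolated) | CC/C=C\C[C@H](O[Si](CC)(CC)CC)/C=C/[C@H]1[C@H](O[Si](C)(C)C(C)(C)C)CC(O[Li])=C1.C[Zn]C | intermediate
15 | (2R,3R,4R)-2-(but-2-yn-1-yl)-4-(tert-butyldimethylsilyloxy)-3-[(3S,1E,5Z)-3-(triethylsilyloxy)octa-1,5-dien-1-yl]cyclopentan-1-one | CC/C=C\C[C@H](O[Si](CC)(CC)CC)/C=C/[C@H]1[C@H](O[Si](C)(C)C(C)(C)C)CC(=O)[C@@H]1CC#CC | intermediate
16 | (2R,3R,4R)-2-(but-2-yn-1-yl)-4-(tert-butyldimethylsilyloxy)-3-[(3S,1E,5Z)-3-hydroxyocta-1,5-dien-1-yl]cyclopentan-1-one | CC/C=C\C[C@H](O)/C=C/[C@H]1[C@H](O[Si](C)(C)C(C)(C)C)CC(=O)[C@@H]1CC#CC | intermediate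
17 | hept-5-ynoic acid | CC#CCCCC(=O)O | starting material
18 | (3S,1E,5Z)-1-[(1R,2R,5R)-2-(but-2-yn-1-yl)-5-(tert-butyldimethylsilyloxy)-3-oxocyclopentyl]octa-1,5-dien-3-yl hept-5-ynoate | CC/C=C\C[C@H](OC(=O)CCCC#CC)/C=C/[C@H]1[C@H](O[Si](C)(C)C(C)(C)C)CC(=O)[C@@H]1CC#CC | intermediate
19 | (3S,1E,5Z)-1-[(1R,2R,5R)-2-(but-2-yn-1-yl)-5-hydroxy-3-oxocyclopentyl]octa-1,5-dien-3-yl hept-5-ynoate | CC/C=C\C[C@H](OC(=O)CCCC#CC)/C=C/[C@H]1[C@H](O)CC(=O)[C@@H]1CC#CC | intermediate
20 | (3S,1E,5Z)-1-[(1R,2R,5R)-5-acetoxy-2-(but-2-yn-1-yl)-3-oxocyclopentyl]octa-1,5-dien-3-yl hept-5-ynoate (metathesis precursor) | CC/C=C\C[C@H](OC(=O)CCCC#CC)/C=C/[C@H]1[C@H](OC(C)=O)CC(=O)[C@@H]1CC#CC | intermediate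
21 | (8R,11R,12R,15S,13E,17Z)-11-acetoxy-9-oxoprosta-13,17-dien-5-yn-1,15-olide (ring B cycloalkyne) | CC/C=C\C[C@H]1/C=C/[C@H]2[C@H](OC(C)=O)CC(=O)[C@@H]2CC#CCCCC(=O)O1 | intermediate
22 | (8R,11R,12R,15S,5Z,13E,17Z)-11-acetoxy-9-oxoprosta-5,13,17-trien-1,15-olide | CC/C=C\C[C@H]1/C=C/[C@H]2[C@H](OC(C)=O)CC(=O)[C@@H]2C/C=C\CCCC(=O)O1 | target

Total step count: 13. Longest linear sequence: 12 steps (steps 1–5 and 7–13, from 1 to 22; step 6 is the only side branch).

Steps most likely to fail

First, step 7. Alkylation of the zinc enolate by the propargylic iodide is slow. Proton exchange between enolate and product, drift of the enolate towards C10, and loss of the C11 silyloxy group by β-elimination may therefore overtake C–C bond formation at C8. The fallback sets out from 8 and 11 and returns at 15. It traps the enolate with an aldehyde, which is fast at −78 °C, and removes the extra oxygen afterwards. The alkenyllithium from 8 (t-BuLi, Et2O, −78 °C) is converted with CuI·PBu3 into the phosphine-complexed organocopper reagent and added to 11. The enolate is quenched with but-2-ynal (CC#CC=O) to give the 7-hydroxy aldol adduct F1 as a mixture of C7 epimers. Phenyl chlorothionoformate with pyridine and catalytic DMAP in CH2Cl2 converts it into the O-phenyl thionocarbonate F2. Barton–McCombie deoxygenation (Bu3SnH, AIBN, toluene, 80 °C) through the propargylic radical then gives 15.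

Second, step 12. The β-acetoxy ketone may lose acetic acid on the sieves or on gentle warming, giving the cross-conjugated cyclopentenone. Slow closure may also let intermolecular metathesis build oligomers. The fallback sets out from 18 and returns at 22, and keeps the robust silyl ether on C11 until ring B is complete. Ring-closing alkyne metathesis of 18 under the conditions of step 12 gives the 11-O-silyl cycloalkyne F3. Lindlar semihydrogenation as in step 13 gives the 11-O-silyl 5Z-lactone F4. HF·pyridine as in step 10 gives prostaglandin E3 1,15-lactone F5. Acetylation as in step 11 then gives 22.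

Third, step 2. The basic alkenyllithium may deprotonate the doubly activated C16 methylene of the skipped aldehyde, so that enolization and olefin migration consume 2 before carbonyl addition. The fallback sets out from 2 and returns at 6. It brings in C13–C14 as a far less basic alkynyl Grignard reagent and makes the iodoalkene by hydrometalation. HC≡CMgBr in THF at −78 to 0 °C adds to 2 to give rac-(Z)-oct-5-en-1-yn-3-ol F6. Cp2Zr(H)Cl (2.2 equiv, THF, rt) hydrozirconates the terminal alkyne syn with zirconium at C13, and I2 at 0 °C then gives 6 directly, bypassing 5.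

Further compounds
F1 | step 7 | 7-hydroxy aldol adduct, 2-(1-hydroxybut-2-yn-1-yl) analogue of 15 (C7 epimers, other centres as in 15) | CC/C=C\C[C@H](O[Si](CC)(CC)CC)/C=C/[C@H]1[C@H](O[Si](C)(C)C(C)(C)C)CC(=O)[C@@H]1C(O)C#CC
F2 | step 7 | O-phenyl thionocarbonate of F1 | CC/C=C\C[C@H](O[Si](CC)(CC)CC)/C=C/[C@H]1[C@H](O[Si](C)(C)C(C)(C)C)CC(=O)[C@@H]1C(OC(=S)Oc2ccccc2)C#CC
F3 | step 12 | (8R,11R,12R,15S,13E,17Z)-11-(tert-butyldimethylsilyloxy)-9-oxoprosta-13,17-dien-5-yn-1,15-olide | CC/C=C\C[C@H]1/C=C/[C@H]2[C@H](O[Si](C)(C)C(C)(C)C)CC(=O)[C@@H]2CC#CCCCC(=O)O1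
F4 | step 12 | (8R,11R,12R,15S,5Z,13E,17Z)-11-(tert-butyldimethylsilyloxy)-9-oxoprosta-5,13,17-trien-1,15-olide | CC/C=C\C[C@H]1/C=C/[C@H]2[C@H](O[Si](C)(C)C(C)(C)C)CC(=O)[C@@H]2C/C=C\CCCC(=O)O1
F5 | step 12 | prostaglandin E3 1,15-lactone, (8R,11R,12R,15S,5Z,13E,17Z)-11-hydroxy-9-oxoprosta-5,13,17-trien-1,15-olide | CC/C=C\C[C@H]1/C=C/[C@H]2[C@H](O)CC(=O)[C@@H]2C/C=C\CCCC(=O)O1
F6 | step 2 | rac-(Z)-oct-5-en-1-yn-3-ol | CC/C=C\CC(O)C#C
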